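**Retrosynthetic overview**

- Target 15 ⇐ 14 ⇐ 13: the 4'-O-silyl group comes off last with buffered fluoride; before that, Mg(II) chelated between the C4 carbonyl and O5 removes the surplus peri benzyl ether.
- 13 ⇐ 12: C2–C3 is disconnected. Forward, a Rh(II) carbenoid at C3 inserts into a benzylic C–H of an O–CH2–aryl ether and closes ring C, the only ring made in the route (rings A and B are bought).
- 12 ⇐ 9 ⇐ 4 + 8: the diazo group comes from deacylative diazo transfer to the methyl ketone, and the two identical aryl ethers from double O-benzylation.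
- 4 ⇐ 1 + 2 (C-diprenylation, then 4-O-methylation); 8 ⇐ 5 (silylation, reduction, bromination).
- Feature: C2 is a benzylic CH bonded to O1 and stands in a 1,6-relationship to C3 (C3–C4–C4a–C8a–O1–C2). Ring A (OMe at C7, prenyl at C6 and C8) is symmetric about the C4a···C7 axis, so O5 and O1 can start as the same 4-silyloxybenzyl ether and either one may react.

Key step: step 9

The prolinate catalyst Rh2(BSP)4 is used as the enantiomer that delivers the (2S) sense at C2.

**Route**

Step 1
Reactants: 1 2,4,6-trihydroxyacetophenone; 2 prenyl bromide (2.1 equiv)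
Product: 3 2,4,6-trihydroxy-3,5-bis(3-methylbut-2-enyl)acetophenone
Conditions: 10% aq. KOH, 0 °C → rt; chromatography
Reagents that add atoms: none
Why: C-alkylation of an acylphloroglucinol phenoxide (the deoxyhumulone-type C-prenylation): in water the solvated phenoxide oxygens are shielded and the two free ring carbons C3 and C5, each flanked by two oxygens, attack prenyl bromide by SN2, the diprenyl compound being separated from mono- and over-alkylated material.

Step 2
Reactants: 3 2,4,6-trihydroxy-3,5-bis(3-methylbut-2-enyl)acetophenone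
Product: 4 2,6-dihydroxy-4-methoxy-3,5-bis(3-methylbut-2-enyl)acetophenone
Conditions: Me2SO4 (1.05 equiv), K2CO3, acetone, rt
Reagents that add atoms: dimethyl sulfate, COS(=O)(=O)OC
Why: Williamson methylation with one equivalent should take the 4-OH, the most acidic hydroxyl (para to the acetyl group) and the only one not hydrogen-bonded to or shielded by the ortho carbonyl, as in the 4-O-methylation of 3,5-dialkylphloroacetophenones.

Step 3
Reactants: 5 4-hydroxybenzaldehyde
Product: 6 4-(triisopropylsilyloxy)benzaldehyde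
Conditions: TIPSCl, imidazole, DMF, rt
Reagents that add atoms: triisopropylsilyl chloride, CC(C)[Si](Cl)(C(C)C)C(C)C
Why: Imidazole-mediated silylation of a phenol; the bulky TIPS group is chosen so that the aryl silyl ether survives carbonate in DMF, LiHMDS and aqueous amine later in the route.

Step 4
Reactants: 6 4-(triisopropylsilyloxy)benzaldehyde
Product: 7 4-(triisopropylsilyloxy)benzyl alcohol
Conditions: NaBH4, THF/MeOH, 0 °C
Reagents that add atoms: none
Why: Borohydride reduction of an aryl aldehyde, which the aryl TIPS ether tolerates in the cold.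

Step 5
Reactants: 7 4-(triisopropylsilyloxy)benzyl alcohol
Product: 8 4-(triisopropylsilyloxy)benzyl bromide
Conditions: CBr4, PPh3, CH2Cl2, 0 °C; short silica plug, used at once
Reagents that add atoms: carbon tetrabromide, BrC(Br)(Br)Br
Why: Appel bromination converts the electron-rich benzylic alcohol to the bromide under neutral conditions, avoiding acid that would ionise it.

Step 6
Reactants: 4 2,6-dihydroxy-4-methoxy-3,5-bis(3-methylbut-2-enyl)acetophenone; 8 4-(triisopropylsilyloxy)benzyl bromide (2.5 equiv)
Product: 9 4-methoxy-3,5-bis(3-methylbut-2-enyl)-2,6-bis[4-(triisopropylsilyloxy)benzyloxy]acetophenone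
Conditions: K2CO3, dry DMF, rt → 45 °C
Reagents that add atoms: none
Why: Double Williamson etherification: both phenols are acidic (ortho to the acetyl group) and, with no free ring position left, their phenoxides should react at oxygen with the reactive primary benzylic bromide in a dipolar aprotic solvent.

Step 7
Reactants: 9 4-methoxy-3,5-bis(3-methylbut-2-enyl)-2,6-bis[4-(triisopropylsilyloxy)benzyloxy]acetophenone
Product: 11 4,4,4-trifluoro-1-{4-methoxy-3,5-bis(3-methylbut-2-enyl)-2,6-bis[4-(triisopropylsilyloxy)benzyloxy]phenyl}butane-1,3-dione, via lithium enolate 10 (not isolated)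
Conditions: LiHMDS (1.1 equiv), THF, −78 °C; CF3CO2CH2CF3 (1.3 equiv), −78 °C; dil. HCl work-up, crude used directly
Reagents that add atoms: 2,2,2-trifluoroethyl trifluoroacetate, O=C(OCC(F)(F)F)C(F)(F)F
Why: The kinetic lithium enolate of the methyl ketone (the only enolisable position) undergoes Claisen-type C-trifluoroacetylation, the activation stage of a detrifluoroacetylative diazo transfer.

Step 8
Reactants: 11 4,4,4-trifluoro-1-{4-methoxy-3,5-bis(3-methylbut-2-enyl)-2,6-bis[4-(triisopropylsilyloxy)benzyloxy]phenyl}butane-1,3-dione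
Product: 12 2-diazo-1-{4-methoxy-3,5-bis(3-methylbut-2-enyl)-2,6-bis[4-(triisopropylsilyloxy)benzyloxy]phenyl}ethanone
Conditions: MsN3 (1.5 equiv), Et3N (1.5 equiv), H2O (1 equiv), MeCN, rt
Reagents that add atoms: methanesulfonyl azide, CS(=O)(=O)N=[N+]=[N-]
Why: Regitz diazo transfer to the activated 1,3-diketone followed by loss of the trifluoroacetyl group as the N-sulfonyl trifluoroacetamide should give the terminal diazoketone under mild amine conditions that the silyl ethers and prenyl groups tolerate.

Step 9
Reactants: 12 2-diazo-1-{4-methoxy-3,5-bis(3-methylbut-2-enyl)-2,6-bis[4-(triisopropylsilyloxy)benzyloxy]phenyl}ethanone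
Product: 13 (2S)-7-methoxy-6,8-bis(3-methylbut-2-enyl)-5-[4-(triisopropylsilyloxy)benzyloxy]-2-[4-(triisopropylsilyloxy)phenyl]chroman-4-one
Conditions: Rh2(BSP)4 (2 mol %; catalyst antipode chosen for the (2S)-chromanone), CH2Cl2, 0 °C → rt, slow addition of 12 (syringe pump, high dilution)
Reagents that add atoms: none
Why: Rh(II) releases N2 from 12 to give an electrophilic rhodium carbenoid at the future C3, which inserts through a concerted, asynchronous three-centre transition state (hydride-like transfer with C–C bond formation, retention at carbon) into a C–H bond of a neighbouring O–CH2–aryl group and so forms C2–C3. The closest known reaction type is the enantioselective Rh(II) carboxylate-catalysed C–H insertion of 2-alkoxyaryl diazoketones to chroman-4-ones. The pyranone ring C (C3, C4, C4a, C8a, O1, C2) is closed by 1,6-insertion, the six-membered mode this tether enforces because the fifth atom of the chain is the ether oxygen. The new stereocentre C2 is set by the catalyst alone: the chiral prolinate ligands around the carbenoid select, among the four benzylic hydrogens of the Cs-symmetric substrate, the pair whose replacement gives (2S). The step needs C–H insertion to win over attack at the ether oxygen (five-ring oxonium ylide, then [1,2]-benzyl shift to a 2-benzylbenzofuran-3-one) and over intermolecular carbene reactions; the substrate helps because the targeted C–H is hydridic (α-oxygen plus electron-rich 4-silyloxyphenyl), the ether oxygen is hindered by substituents on both sides, both ortho oxygens carry the same group so either side gives the same constitution, and the prenyl alkenes sit meta to the diazoacetyl group, where intramolecular cyclopropanation would need an impossible four-atom meta bridge. Slow addition at high dilution should keep carbene dimerisation and intermolecular cyclopropanation down.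

Step 10
Reactants: 13 (2S)-7-methoxy-6,8-bis(3-methylbut-2-enyl)-5-[4-(triisopropylsilyloxy)benzyloxy]-2-[4-(triisopropylsilyloxy)phenyl]chroman-4-one
Product: 14 (2S)-5-hydroxy-7-methoxy-6,8-bis(3-methylbut-2-enyl)-2-[4-(triisopropylsilyloxy)phenyl]chroman-4-one
Conditions: MgBr2·OEt2 (3 equiv), toluene/Et2O, rt → 40 °C; aq. NH4Cl
Reagents that add atoms: none
Why: Chelation-assisted ether cleavage (the known MgBr2 debenzylation ortho to a carbonyl): Mg(II) binds the C4 carbonyl and the peri O5 and bromide displaces the electron-rich benzyl group at its primary carbon, whereas the secondary C2–O1 bond cannot be chelated and the silyl ether and alkenes are inert, so C2 should keep its configuration.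

Step 11
Reactants: 14 (2S)-5-hydroxy-7-methoxy-6,8-bis(3-methylbut-2-enyl)-2-[4-(triisopropylsilyloxy)phenyl]chroman-4-one
Product: 15 (2S)-5-hydroxy-2-(4-hydroxyphenyl)-7-methoxy-6,8-bis(3-methylbut-2-enyl)chroman-4-one
Conditions: TBAF/AcOH (1:1, 1.5 equiv), THF, 0 °C
Reagents that add atoms: none
Why: Fluoride desilylation of the aryl silyl ether, buffered with acetic acid so that no free phenoxide arises that could open the flavanone by retro-oxa-Michael reaction and racemise C2.

**Compound list**

1 | 2,4,6-trihydroxyacetophenone | CC(=O)c1c(O)cc(O)cc1O | starting material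
2 | prenyl bromide (1-bromo-3-methylbut-2-ene) | CC(C)=CCBr | starting material
3 | 2,4,6-trihydroxy-3,5-bis(3-methylbut-2-enyl)acetophenone | CC(=O)c1c(O)c(CC=C(C)C)c(O)c(CC=C(C)C)c1O | intermediate
4 | 2,6-dihydroxy-4-methoxy-3,5-bis(3-methylbut-2-enyl)acetophenone | CC(=O)c1c(O)c(CC=C(C)C)c(OC)c(CC=C(C)C)c1O | intermediate
5 | 4-hydroxybenzaldehyde | O=Cc1ccc(O)cc1 | starting material
6 | 4-(triisopropylsilyloxy)benzaldehyde | O=Cc1ccc(O[Si](C(C)C)(C(C)C)C(C)C)cc1 | intermediate
7 | 4-(triisopropylsilyloxy)benzyl alcohol | OCc1ccc(O[Si](C(C)C)(C(C)C)C(C)C)cc1 | intermediate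
8 | 4-(triisopropylsilyloxy)benzyl bromide | BrCc1ccc(O[Si](C(C)C)(C(C)C)C(C)C)cc1 | intermediate
9 | 4-methoxy-3,5-bis(3-methylbut-2-enyl)-2,6-bis[4-(triisopropylsilyloxy)benzyloxy]acetophenone | CC(=O)c1c(OCc2ccc(O[Si](C(C)C)(C(C)C)C(C)C)cc2)c(CC=C(C)C)c(OC)c(CC=C(C)C)c1OCc3ccc(O[Si](C(C)C)(C(C)C)C(C)C)cc3 | intermediate
10 | lithium enolate of 9 (not isolated) | [Li]OC(=C)c1c(OCc2ccc(O[Si](C(C)C)(C(C)C)C(C)C)cc2)c(CC=C(C)C)c(OC)c(CC=C(C)C)c1OCc3ccc(O[Si](C(C)C)(C(C)C)C(C)C)cc3 | intermediate
11 | 4,4,4-trifluoro-1-{4-methoxy-3,5-bis(3-methylbut-2-enyl)-2,6-bis[4-(triisopropylsilyloxy)benzyloxy]phenyl}butane-1,3-dione | O=C(CC(=O)C(F)(F)F)c1c(OCc2ccc(O[Si](C(C)C)(C(C)C)C(C)C)cc2)c(CC=C(C)C)c(OC)c(CC=C(C)C)c1OCc3ccc(O[Si](C(C)C)(C(C)C)C(C)C)cc3 | intermediate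
12 | 2-diazo-1-{4-methoxy-3,5-bis(3-methylbut-2-enyl)-2,6-bis[4-(triisopropylsilyloxy)benzyloxy]phenyl}ethanone | [N-]=[N+]=CC(=O)c1c(OCc2ccc(O[Si](C(C)C)(C(C)C)C(C)C)cc2)c(CC=C(C)C)c(OC)c(CC=C(C)C)c1OCc3ccc(O[Si](C(C)C)(C(C)C)C(C)C)cc3 | intermediate
13 | (2S)-7-methoxy-6,8-bis(3-methylbut-2-enyl)-5-[4-(triisopropylsilyloxy)benzyloxy]-2-[4-(triisopropylsilyloxy)phenyl]chroman-4-one | COc1c(CC=C(C)C)c(OCc3ccc(O[Si](C(C)C)(C(C)C)C(C)C)cc3)c2c(c1CC=C(C)C)O[C@H](c1ccc(O[Si](C(C)C)(C(C)C)C(C)C)cc1)CC2=O | intermediate
14 | (2S)-5-hydroxy-7-methoxy-6,8-bis(3-methylbut-2-enyl)-2-[4-(triisopropylsilyloxy)phenyl]chroman-4-one | COc1c(CC=C(C)C)c(O)c2c(c1CC=C(C)C)O[C@H](c1ccc(O[Si](C(C)C)(C(C)C)C(C)C)cc1)CC2=O | intermediate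
15 | (2S)-5-hydroxy-2-(4-hydroxyphenyl)-7-methoxy-6,8-bis(3-methylbut-2-enyl)chroman-4-one | COc1c(CC=C(C)C)c(O)c2c(c1CC=C(C)C)O[C@H](c1ccc(O)cc1)CC2=O | target

**Step count**

Total step count: 11. Longest linear sequence: 9 steps (5 → 15, steps 3–11); the branch from 1 is 8 steps.

**Steps most likely to fail**

1. Step 9 (key step). The carbenoid may be captured by the ether oxygen, with ylide formation and benzyl migration, faster than it inserts into C–H. Discrimination between the enantiotopic hydrogens by an acceptor-only carbenoid may also be weak.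
 - The fallback sets out from 4 (with 8) and comes back at 13; it builds the C2–aryl bond instead of C2–C3.
 - 4 is mono-alkylated with one equivalent of 8 (K2CO3, acetone, rt) to 2-hydroxy-4-methoxy-3,5-bis(3-methylbut-2-enyl)-6-[4-(triisopropylsilyloxy)benzyloxy]acetophenone F1.
 - Condensation with DMF dimethyl acetal (toluene, 90 °C) gives the enaminone (E)-3-(dimethylamino)-1-{2-hydroxy-4-methoxy-3,5-bis(3-methylbut-2-enyl)-6-[4-(triisopropylsilyloxy)benzyloxy]phenyl}prop-2-en-1-one F2.
 - F2 cyclises with loss of dimethylamine (cat. p-TsOH, toluene, 60 °C) to 7-methoxy-6,8-bis(3-methylbut-2-enyl)-5-[4-(triisopropylsilyloxy)benzyloxy]chromen-4-one F3.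
 - The aryl donor is made from 4-bromophenol through (4-bromophenoxy)triisopropylsilane F4 (TIPSCl, imidazole) and 4-(triisopropylsilyloxy)phenylboronic acid F5 (n-BuLi, THF, −78 °C; B(OiPr)3; dilute acid).
 - Rhodium-catalysed asymmetric 1,4-addition of F5 to F3 then gives 13. This is a known flavanone-forming reaction of chromones ([Rh(OH)(cod)]2 with an electron-poor chiral bisphosphine such as MeO-F12-BIPHEP, toluene/H2O, rt), with the ligand antipode chosen to deliver 2S.

2. Step 6. The bromide 8 may be desilylated by carbonate or phenoxide and collapse through a quinone methide. The second etherification may also stall, because the remaining hydroxyl is hydrogen-bonded and flanked on both sides.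
 - The fallback sets out from 4 and 7 and comes back at 9; it makes no new compound (F0).
 - Both hydroxyls are etherified by a double Mitsunobu reaction with alcohol 7 (PPh3, DIAD, THF, 0 °C → rt, high concentration). This activates the alcohol in situ, so no free benzylic halide and no basic phenoxide are present.

3. Step 1. Alkylation is statistical: O-prenylation, mono-prenylation and geminal C-diprenylation with dearomatisation compete. Step 2 must afterwards differentiate three hydroxyls.
 - The fallback sets out from 1 and comes back at 4.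
 - 1 is methylated selectively at the 4-OH (Me2SO4 1 equiv, K2CO3, acetone) to 2,6-dihydroxy-4-methoxyacetophenone F6.
 - Double O-prenylation with 2 (K2CO3, DMF) gives 4-methoxy-2,6-bis(3-methylbut-2-enyloxy)acetophenone F7.
 - Heating F7 in N,N-diethylaniline (about 190 °C) should move each prenyl group by aromatic Claisen rearrangement to the ortho ring carbon and by Cope rearrangement on to the para carbon (para-Claisen–Cope sequence). Both termini are C3 and C5, so this should deliver 4 and avoids the regioselective methylation of step 2.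

**Further compounds**

F1 | step 9 | 2-hydroxy-4-methoxy-3,5-bis(3-methylbut-2-enyl)-6-[4-(triisopropylsilyloxy)benzyloxy]acetophenone | CC(=O)c1c(O)c(CC=C(C)C)c(OC)c(CC=C(C)C)c1OCc2ccc(O[Si](C(C)C)(C(C)C)C(C)C)cc2
F2 | step 9 | (E)-3-(dimethylamino)-1-{2-hydroxy-4-methoxy-3,5-bis(3-methylbut-2-enyl)-6-[4-(triisopropylsilyloxy)benzyloxy]phenyl}prop-2-en-1-one | CN(C)/C=C/C(=O)c1c(O)c(CC=C(C)C)c(OC)c(CC=C(C)C)c1OCc2ccc(O[Si](C(C)C)(C(C)C)C(C)C)cc2
F3 | step 9 | 7-methoxy-6,8-bis(3-methylbut-2-enyl)-5-[4-(triisopropylsilyloxy)benzyloxy]chromen-4-one | COc1c(CC=C(C)C)c(OCc3ccc(O[Si](C(C)C)(C(C)C)C(C)C)cc3)c2c(c1CC=C(C)C)OC=CC2=O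
F4 | step 9 | (4-bromophenoxy)triisopropylsilane | CC(C)[Si](Oc1ccc(Br)cc1)(C(C)C)C(C)C
F5 | step 9 | 4-(triisopropylsilyloxy)phenylboronic acid | OB(O)c1ccc(O[Si](C(C)C)(C(C)C)C(C)C)cc1
F0 | step 6 | none | none
F6 | step 1 | 2,6-dihydroxy-4-methoxyacetophenone | CC(=O)c1c(O)cc(OC)cc1O
F7 | step 1 | 4-methoxy-2,6-bis(3-methylbut-2-enyloxy)acetophenone | CC(=O)c1c(OCC=C(C)C)cc(OC)cc1OCC=C(C)C
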